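With 1.40 M of starting material against 0.240 M of coupling partner in the epsilon run, you have less partner than substrate, so your hunch of a low share on starting material is sound, and you can put a number on it.

| flask | starting material | coupling partner | time |
|---|---|---|---|
| eta | 0.200 M | 0.240 M |  |
| beta | 0.600 M | 0.240 M |  |
| gamma | 0.200 M | 0.480 M |  |
| epsilon | 1.40 M | 0.240 M | 63 min |

| run | time / min | [product] / M |
|---|---|---|
| eta run | 2.8 | 0.0040 |
| eta run | 8.5 | 0.0253 |
| eta run | 16 | 0.0559 |
| eta run | 26 | 0.0859 |
| eta run | 37 | 0.1101 |
| eta run | 49 | 0.1308 |
| eta run | 63 | 0.1484 |
| beta run | 2.8 | 0.0095 |
| beta run | 8.5 | 0.0517 |
| beta run | 16 | 0.1028 |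
| beta run | 26 | 0.1538 |
| beta run | 37 | 0.1902 |
| beta run | 49 | 0.2132 |
| beta run | 63 | 0.2261 |
| gamma run | 2.8 | 0.0076 |
| gamma run | 8.5 | 0.0380 |
| gamma run | 16 | 0.0804 |
| gamma run | 26 | 0.1204 |
| gamma run | 37 | 0.1498 |
| gamma run | 49 | 0.1686 |
| gamma run | 63 | 0.1824 |

(readings scatter by 0.001 M)

- Overall: starting material + coupling partner -> product.
- Constant volume, constant temperature.
- Bound and free are read together.
- "The second partner" is coupling partner.
- An order is taken over about fifteen percent of the charge, up and down.

- apparent order in [coupling partner] of the starting rate, round the charge of the eta run (the rate where two percent of its starting material have turned into product)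
- apparent order in [starting material] of the starting rate, round the charge of the eta run (the rate where two percent of its starting material have turned into product) (one fixed amount of product, the same in the runs compared)
- product in the epsilon run at 63 min, as a share of the starting material charged

1. In the epsilon run, coupling partner is the limiting reagent. One of it makes one of product, so the share stops at 17.1%.

2. In the beta run, 5.79% of the coupling partner has not become product at 63 min. The epsilon run has more starting material than the beta run, so I expect a smaller remainder there and put the share between 16.1% and 17.1%.

3. For the orders, compare runs at one fixed amount of product, 0.0253 M, which the eta run shows at 8.5 min. Reading straight between neighbouring readings, the gamma run gets there at 6.12 min and the beta run at 4.93 min.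

4. Divide the logarithm of the time ratio by the logarithm of the charge ratio. From the eta run to the gamma run this gives 0.474, the clock order in coupling partner. From the eta run to the beta run, the same rule gives 0.495 in starting material. I commit to these two values.

5. The forecast, reading “a ping-pong-like form”, gives 0.56 in coupling partner and 0.52 in starting material, both above my values, and a share of 16.4%.

6. The flask gives 0.42 in coupling partner, 0.45 in starting material and a share of 16.9%.

    starting material + coupling partner ⇌ intermediate (1.026 M⁻¹ min⁻¹, 0.1428 min⁻¹)
    intermediate → product (0.1164 min⁻¹)
    2 starting material ⇌ idle substrate dimer, settled at all times (3.110 M⁻¹)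
    2 coupling partner ⇌ idle reagent dimer, settled at all times (4.240 M⁻¹)

The order in coupling partner stands at 0.42, and the pairing of coupling partner into idle reagent dimer holds it down: with that binding taken away, the order is 0.58. The clock order carries to a later mark in the gamma run. In the eta run, the product made comes to a quarter of the starting material charged at 14.6 min. Dividing that time by the charge ratio raised to 0.474 gives 10.5 min for the gamma run, whose product comes to that same amount at 10.4 min.

(The data are calculated for an exercise.)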